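Readings and results were generated by integration with constants of no real substance.

Two questions are asked of these flasks, and the second gets the harder thought.

| setting | eta | epsilon | theta |
|---|---|---|---|
| Z | 0.400 M | 0.800 M | 1.20 M |
| E | 0.600 M | 0.600 M | 1.80 M |
| time |  |  | 27 min |

| run | time / min | [L] / M |
|---|---|---|
| eta run | 1.2 | 0.020 |
| eta run | 3.6 | 0.022 |
| eta run | 7.0 | 0.061 |
| eta run | 11 | 0.123 |
| eta run | 16 | 0.175 |
| eta run | 21 | 0.210 |
| eta run | 27 | 0.239 |
| epsilon run | 1.2 | 0.019 |
| epsilon run | 3.6 | 0.064 |
| epsilon run | 7.0 | 0.189 |
| epsilon run | 11 | 0.314 |
| epsilon run | 16 | 0.406 |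
| epsilon run | 21 | 0.428 |
| epsilon run | 27 | 0.421 |

(readings scatter by 0.006 M)

- how the opening rate goes with [Z] round the charge of the eta run: the exponent of the rate at two percent of Z gone to L (one fixed amount of L, the same in the runs compared)
- L in the theta run at 27 min, as a share of the Z charged

For the order, you compare rates at equal [L], because the eta run gains faster from 7.0 min to 11 min than from 1.2 min to 3.6 min. [L] nearly matches at 7.0 min in eta and 3.6 min in epsilon. There the slopes across the neighbouring readings stand in the ratio 2.15, and the [Z] left in the ratio 2.17. With the same E charged, my order is 0.988.

Now turn the second question round. For theta to turn all its Z into L, you would expect the runs so far to show such a full turnover, and in epsilon that means [L] climbing to the charge of its limiting reagent, the 0.600 M of E, which is less than its Z. Its highest reading is 0.428 M, short by 0.172 M. So I carry the kept share, the highest [L] read over the charge of the limiting reagent, which is 71.3 %, give or take 1.00 %. In theta Z limits, so my rough estimate for 27 min is that share of its Z, which assumes that theta then stands as epsilon stood at its highest reading.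

The forecast says 1 and 84 %, above my share, reading epsilon's levelling “with E unspent, which suggests equilibrium”.

The flask gives 1.0 and 69.7 %.

    Z + E → L + J (0.02478 /M/min)
    Z + E + L → 2 L (0.7140 /M²/min)
    L → Jo (0.01506 /min)

The epsilon rate over the eta rate, both where the same small amount of L has been made, is 2.0. The theta share lies 1.6 percentage points below the kept share, and at 27 min in theta the step L → Jo is removing L at 0.0126 M/min. Used once more, on the eta run, where Z limits, the kept share gives 0.285 M, and the last eta reading, at 27 min, is 0.239 M.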